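## Structural features

The target is an elemane-type cyclohexane (ring C5–C10). C10 is quaternary (methyl C14, vinyl C1=C2), C9 is a methylene, C8 carries the ester oxygen, C7 carries the acrylic acid unit C11(=C13)–C12O2H, C6 carries a free hydroxyl, and C5 carries the 2-propenyl unit C4(=C3)–C15H2OH. The acyl group on O8 is (3'R)-3,4-dihydroxy-2-methylenebutanoyl. C5, C6, C7 and C8 are four stereocentres in a row and C10 adjoins C5; the configuration is 5S,6S,7S,8S,10S. Taking β as the ring face of the C14 methyl, O6 and C11 are β, while the C5 substituent, O8 and the vinyl group are α. Fragile features are the two 2-substituted acrylic units (Michael acceptors), four terminal alkenes, the γ-hydroxy acid C6–OH/C12 (cis on the ring, so it lactonises under acid), and the side-chain 4'-hydroxyl, which under base can expel O8 by closing a five-membered lactone. The real difficulty is twofold: the methyl and vinyl groups on C10 are too alike in size for steric substrate control, and the C6–C7–C8 triad needs a cis then a trans relation. The key step uses O6 as the anchor of a two-carbon radical that is delivered to C7 of a C7=C8 alkene in ring C5–C10; the tether fixes C7 and the new ring directs oxygen capture at C8.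

## Logic of the disconnections

(a) 27 ⇒ 26. The C12–OH bond of the acid is cut back to the lactol oxidation level. The carboxyl is made last because O6 would lactonise onto it in any acidic step. The forward step must oxidise an aldehyde tautomer beside free alcohols and four alkenes at mild pH.

(b) 26 ⇒ 25. The C11=C13 bond is cut, leaving a C11 methylene next to the masked C12 aldehyde. This removes the second acrylic unit. The forward step needs a one-carbon Mannich condensation that tolerates the C8 acrylate and free hydroxyls.

(c) 25 ⇒ 24. The O–C bonds of the ethyl acetal, the acetonide and the O15–Si bond are cut together. All three are acid-labile, so one hydrolysis before the acid exists replaces three deprotections.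

(d) 24 ⇒ 18 + 22. The C8–O acyl bond is cut. This makes the route convergent and defers the base-sensitive side chain. The forward step must acylate a hindered secondary hydroxyl with an acrylic acid without conjugate addition.

(e) 22 ⇒ 21 ⇒ 20 ⇒ 19. C1' is taken back to the aldehyde, the C2' methylene is cut, and the aldehyde is taken back to the alcohol. C3' then comes from a commercial C4 building block and is never touched.

(f) 18 ⇒ 17. The O8–H bond is traced to an O8–N bond. The aminoxy group is what the key step leaves and doubles as the protection of O8. The forward step must cleave N–O without hydrolysing the acetal.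

(g) 17 ⇒ 15 + 16. The C7–C11 and C8–O bonds are cut. This removes one ring and two stereocentres and reduces the problem to a cyclohexenol carrying only C5, C6 and C10. The forward step needs ring closure before radical capture and capture on the face opposite C11.

(h) 15 ⇒ 13 + 14. The O6–C12 bond and the C11–Br bond are cut. The forward step is a haloetherification of 14 that must ignore the three other alkenes.

(i) 13 ⇒ 11 ⇒ 10 ⇒ 9 ⇒ 8. The C6–O bond with the C7=C8 alkene is traced to a 6,7-epoxide (allylic transposition); the O15–Si bond is cut and C15 is returned to the ester level. The ring alkene of 8 is then the only nucleophilic alkene. The forward sequence needs epoxidation anti to the C5 substituent and epoxide opening at C7.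

(j) 8 ⇒ 5. The C4=C3 bond is cut, leaving an acetate arm on C5.

(k) 5 ⇒ 4. The C1=C2 bond is cut to a formyl group on C10, the activating group of a dienophile.

(l) 4 ⇒ 2 + 3. The C5–C10 and C8–C9 bonds are cut (Diels–Alder). Ring, quaternary centre and C5 arise together, and the C6=C7 alkene is already in place. The forward step needs ortho regiochemistry, endo orientation of the formyl group (formyl cis to the C5 arm) and catalyst control of the enal face.

(m) 2 ⇒ 1. Only a double-bond position changes; 1 is a bulk chemical.

## Other disconnections considered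

Alternative 1: The cut is C1–C10 and C4–C5, read as two bonds of a cyclobutane. Forward, irradiation of the silyloxy enone A1 with allene A2 should give the head-to-head, cis-fused methylenecyclobutane A3. After the exocyclic double bond is moved into the four-membered ring, ring-opening metathesis with ethylene A4 (second-generation Grubbs catalyst) would release the C10 vinyl and the C5 isopropenyl groups.
- In its favour: C10 and C5 are formed in one catalyst-free step, and the cis ring fusion forces the two alkenyl groups cis, as the target needs. On this point it is the better plan, since the chosen route depends on endo selectivity and a chiral catalyst.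
- Against it: only the remote C8 stereocentre steers the facial approach. In A3 the C8 oxygen lies on the face opposite C1, whereas the target has O8 and the vinyl group on the same face, so C8 must be inverted. A3 is also a β-silyloxy ketone prone to elimination. C7 is an unfunctionalised methylene, so C11–C13, the C6 configuration and the C15 oxidation all remain.
- Comparison: on mechanism, the triplet 1,4-diradical closes under strain control only, while in the chosen plan a tether fixes C7 and the new ring directs C8. On step economy it is equal up to the carbocycle but has the longer endgame.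

Alternative 2: The cut is C9–C10. Forward, anodic oxidation of the acyclic enol ether–allylsilane A5 gives a radical cation; C10 of the allylsilane bonds to C9, the silyl group leaves, and methanol traps C8 as the ketal A6.
- In its favour: ring, quaternary centre and vinyl group appear in one reagent-free step. A6 already carries C5, C6 and C7 with the right substituents, so the ring closure is late. In this it equals the chosen plan, and in oxidant economy it is better.
- Against it: the C10 configuration must come from a chair-like transition state that distinguishes methyl from the nascent vinyl group only weakly. The radical cation can also be intercepted by the two 1,1-disubstituted alkenes. A5 needs three contiguous acyclic stereocentres. Later the C8 ketone must be reduced to the α-alcohol, and the C7 isopropenyl group must be oxidised to the acrylic acid in the presence of a second alkene of the same type.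
- Comparison: both key steps are open-shell cyclisations. The chosen one is intramolecular through a short tether with a predictable cis fusion, while the anodic one relies on conformational preference. Overall length is expected to be similar or greater.

Alternative 3: The cut is C4–C5 and C10–C14, with no ring formed. Forward, the alkenyl cuprate made from bromide A8 adds to the enoate A7 anti to the C6 silyloxy group, and the ester enolate is methylated anti to the new C5 substituent, giving A9.
- In its favour: the trans C5/C6 relation and the C10 configuration come from well-understood vicinal substrate control, and the C4 unit arrives complete. On these two points it is better than the chosen plan, which needs an epoxide transposition for C6 and a separate methylenation at C4.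
- Against it: C7, C8 and C9 of A9 are bare methylenes, so the C7=C8 alkene has to be introduced afterwards by oxidation at C6, dehydrogenation and reduction. The ester must also be converted to the vinyl group in three operations.
- Comparison: this is a different entry to the cyclisation substrate, not a rival to the radical step, which would still be needed for C7 and C8. It is clearly longer.

Key step: step 10

Assumption (step 2): the (R)-oxazaborolidinium salt is taken to expose the face of 3 that leads to (6R)-4, following the formyl C–H···O binding model for 2-substituted acroleins; if the sense is the opposite, the (S)-catalyst is used and nothing else changes.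

Assumption (materials): 1, 3, 14, 16 and 19 are bought.

Convention for names: elemane numbering as above; β is the face of the C14 methyl.

## Route

Step 1
Reactants: 1 ethyl sorbate (ethyl (2E,4E)-hexa-2,4-dienoate)
Product: 2 ethyl (3E)-hexa-3,5-dienoate
Conditions: LiN(i-Pr)2, HMPA, THF, −78 °C; then AcOH, −78 °C
Reagents that add atoms: none
Why: Deconjugative protonation: the extended lithium enolate is protonated kinetically at the α-carbon, which moves the diene out of conjugation and gives an (E)-1-substituted butadiene with an acetate arm.

Step 2
Reactants: 2 ethyl (3E)-hexa-3,5-dienoate; 3 methacrolein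
Product: 4 ethyl 2-[(1S,6R)-6-formyl-6-methylcyclohex-2-en-1-yl]acetate
Conditions: (R)-o-tolyl-oxazaborolidinium triflimide [from (R)-α,α-diphenylprolinol, o-tolylboroxine, Tf2NH] (10 mol %), CH2Cl2, −78 → −40 °C
Reagents that add atoms: none
Why: Catalytic asymmetric Diels–Alder reaction of a 2-substituted acrolein; the substituted diene terminus bonds to the formyl-bearing carbon (ortho orientation), forming C5–C10 and C8–C9. The endo position of the Lewis-acid-bound formyl group places it cis to the acetate arm (C10 relative to C5), and the chiral boron Lewis acid selects the enal face (absolute configuration).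

Step 3
Reactants: 4 ethyl 2-[(1S,6R)-6-formyl-6-methylcyclohex-2-en-1-yl]acetate
Product: 5 ethyl 2-[(1S,6S)-6-ethenyl-6-methylcyclohex-2-en-1-yl]acetate
Conditions: Ph3PCH3Br, KOtBu, THF, 0 °C
Reagents that add atoms: methyltriphenylphosphonium bromide, C[P+](c1ccccc1)(c1ccccc1)c1ccccc1.[Br-]
Why: Wittig methylenation; the aldehyde on the quaternary carbon cannot enolise and reacts much faster than the ester, so C5 and C10 are untouched.

Step 4
Reactants: 5 ethyl 2-[(1S,6S)-6-ethenyl-6-methylcyclohex-2-en-1-yl]acetate
Product: 8 ethyl 2-[(1S,6S)-6-ethenyl-6-methylcyclohex-2-en-1-yl]prop-2-enoate, via Mannich base 6 (not isolated), via ammonium iodide 7 (not isolated)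
Conditions: LiN(i-Pr)2, THF, −78 °C; CH2=NMe2+ I−, −78 °C → rt; MeI, rt; then aq. NaHCO3, rt
Reagents that add atoms: N,N-dimethylmethyleneiminium iodide, C=[N+](C)C.[I-]
Why: Ester enolate Mannich reaction, N-quaternisation and E1cB loss of trimethylamine (α-methylenation of an ester). The weak base in the last stage should not move the new double bond into conjugation with the ring, and C5 is not acidic under these conditions.

Step 5
Reactants: 8 ethyl 2-[(1S,6S)-6-ethenyl-6-methylcyclohex-2-en-1-yl]prop-2-enoate
Product: 9 6β,7β-epoxide of 8 (oxirane oxygen on the face of the C14 methyl; trans to the C5 substituent)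
Conditions: mCPBA, NaHCO3, CH2Cl2, 0 °C
Reagents that add atoms: 3-chloroperbenzoic acid, O=C(OO)c1cccc(Cl)c1
Why: Peracid epoxidation; the cis-disubstituted ring alkene is the only electron-rich alkene (the acrylate is deactivated and the vinyl group is monosubstituted). The peracid should approach anti to the branched substituent on the adjacent C5, which places the oxygen β.

Step 6
Reactants: 9 6β,7β-epoxide of 8
Product: 10 2-substituted prop-2-en-1-ol (C15 alcohol; 6β,7β-epoxide retained)
Conditions: i-Bu2AlH (2.5 equiv), CH2Cl2, −78 °C; aq. KNaC4H4O6
Reagents that add atoms: none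
Why: 1,2-Reduction of the acrylate ester to the allylic alcohol by the aluminium hydride; at −78 °C the epoxide should not be opened.

Step 7
Reactants: 10 C15 alcohol with 6β,7β-epoxide
Product: 11 15-O-tert-butyldimethylsilyl ether of 10
Conditions: TBSCl, imidazole, CH2Cl2, 0 °C → rt
Reagents that add atoms: tert-butyldimethylsilyl chloride, CC(C)(C)[Si](C)(C)Cl
Why: Silylation of the only hydroxyl. A silyl ether is chosen for O15 in place of a benzyl-type ether because it is inert to NBS, stannyl radicals and zinc, and later leaves in the same acid step as the two acetals.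

Step 8
Reactants: 11 15-O-silyl 6β,7β-epoxide
Product: 13 (1R,5S,6S)-6-[3-(tert-butyldimethylsilyloxy)prop-1-en-2-yl]-5-ethenyl-5-methylcyclohex-2-en-1-ol, via hydroxy selenide 12 (not isolated)
Conditions: (PhSe)2, NaBH4, EtOH, 0 °C → reflux; then THF, 30% H2O2, 0 °C → rt
Reagents that add atoms: none
Why: Phenylselenide opens the epoxide by SN2 at C7, the carbon remote from the branched C5, so the C6–O bond is kept β and trans to the C5 substituent. Oxidation to the selenoxide and syn elimination, which runs away from the carbinol carbon, gives the C7=C8 alkene (epoxide to allylic alcohol transposition).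

Step 9
Reactants: 13 6β-allylic alcohol; 14 ethyl vinyl ether
Product: 15 6β-O-(2-bromo-1-ethoxyethyl) ether of 13 (bromoacetal; acetal carbon as epimers)
Conditions: NBS, CH2Cl2, −40 → 0 °C
Reagents that add atoms: N-bromosuccinimide, O=C1CCC(=O)N1Br
Why: Bromoetherification of the enol ether (Ueno–Stork acetal formation); the electron-rich vinyl ether takes up bromine far faster than the other alkenes, and the C6 hydroxyl captures the oxocarbenium ion.

Step 10
Reactants: 15 bromoacetal; 16 2,2,6,6-tetramethylpiperidin-1-oxyl
Product: 17 cis-fused 2-ethoxyhexahydrobenzofuran (C7–C11 bond β; 8α-(2,2,6,6-tetramethylpiperidin-1-yl)oxy; 15-O-silyl; acetal epimers)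
Conditions: (Bu3Sn)2 (1.2 equiv), hν (sunlamp, Pyrex), PhH, 70 °C; 16 (2.5 equiv) in PhH added by syringe pump over 8 h
Reagents that add atoms: none
Why: Photolysis of the ditin gives stannyl radicals that abstract bromine from 15; the primary C11 radical closes onto C7 (C7–C11 bond, tetrahydrofuran ring) and the secondary C8 radical couples with the nitroxide (C8–O bond). The closest known reaction type is the Ueno–Stork haloacetal cyclisation terminated by a persistent nitroxide (or by oxygen) in place of hydrogen transfer. The ring closes 5-exo-trig; the two-atom tether from O6 can only reach the alkene face on which O6 stands, so the fusion is cis and C11 is β (C7 is set by the tether). C8 is set by approach control: the bulky nitroxide adds anti to the new C7–C11 bond on the convex face of the bicycle, giving O8 α, trans to C11. The step needs ring closure before capture, which is secured by feeding the nitroxide slowly so that its stationary concentration stays low, and by the absence of any hydride donor. It also needs site selectivity: C7=C8 is the only alkene within reach of a five-membered transition state, the C4 methylene would require a trans-fused 6-exo or 7-endo closure, the C10 vinyl is out of reach, and 1,5-hydrogen transfer from C5 should be slower than 5-exo closure. Both acetal epimers should cyclise, and C12 is kept at the aldehyde oxidation level.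

Step 11
Reactants: 17 8α-aminoxy bicyclic acetal
Product: 18 8α-alcohol (ethyl acetal and 15-O-silyl ether retained)
Conditions: Zn dust, AcOH–THF (1:2), 45 °C
Reagents that add atoms: none
Why: Zinc reduction of the alkoxyamine N–O bond, assisted by N-protonation; water is left out so that the acetal and the silyl ether are not hydrolysed, and no stereocentre is touched.

Step 12
Reactants: 19 (R)-2-(2,2-dimethyl-1,3-dioxolan-4-yl)ethanol
Product: 20 (R)-2-(2,2-dimethyl-1,3-dioxolan-4-yl)acetaldehyde
Conditions: PhI(OAc)2, TEMPO (10 mol %), CH2Cl2, rt
Reagents that add atoms: none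
Why: Nitroxyl-catalysed oxidation of a primary alcohol to the aldehyde with a hypervalent iodine co-oxidant; the neutral medium keeps the acetonide and avoids β-elimination.

Step 13
Reactants: 20 (R)-2-(2,2-dimethyl-1,3-dioxolan-4-yl)acetaldehyde
Product: 21 2-[(4R)-2,2-dimethyl-1,3-dioxolan-4-yl]prop-2-enal
Conditions: CH2=NMe2+ I−, Et3N, CH2Cl2, rt
Reagents that add atoms: N,N-dimethylmethyleneiminium iodide, C=[N+](C)C.[I-]
Why: Mannich reaction of the aldehyde with the preformed iminium salt and loss of dimethylamine (α-methylenation). The C3' stereocentre is not deprotonated, and the tertiary amine is too weak a base to expel the β-oxygen.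

Step 14
Reactants: 21 2-[(4R)-2,2-dimethyl-1,3-dioxolan-4-yl]prop-2-enal
Product: 22 2-[(4R)-2,2-dimethyl-1,3-dioxolan-4-yl]prop-2-enoic acid
Conditions: NaClO2, NaH2PO4, 2-methylbut-2-ene, t-BuOH–H2O, 0 °C → rt
Reagents that add atoms: sodium chlorite, [Na+].[O-]Cl=O
Why: Pinnick oxidation of a 2-substituted acrolein to the acrylic acid; the alkene scavenger removes hypochlorous acid, and the buffered medium leaves the acetonide intact.

Step 15
Reactants: 18 8α-alcohol; 22 2-[(4R)-2,2-dimethyl-1,3-dioxolan-4-yl]prop-2-enoic acid
Product: 24 8α ester of 18 with acid 22 (ethyl acetal; acetonide; 15-O-silyl ether), via mixed anhydride 23 (not isolated)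
Conditions: 2,4,6-trichlorobenzoyl chloride, Et3N, THF, rt; then 18, DMAP, toluene, rt
Reagents that add atoms: none
Why: Yamaguchi esterification; DMAP attacks the mixed anhydride at the less hindered acrylic carbonyl and the acylpyridinium acylates the only free hydroxyl of 18, with retention at C8.

Step 16
Reactants: 24 fully protected 8α ester
Product: 25 lactol (C12 hemiacetal epimers) with free 15-OH and free side-chain diol
Conditions: AcOH–H2O–THF (3:1:1), 40 °C
Reagents that add atoms: water, O
Why: Acid hydrolysis of the three acid-labile groups in one operation (acetal to lactol through the ring oxocarbenium ion, ketal to diol, silyl ether to alcohol). It is done before the carboxyl exists, and the weak acid should spare both esters.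

Step 17
Reactants: 25 lactol
Product: 26 11(13)-methylene lactol (in ring–chain equilibrium with the 6β-hydroxy-12-al)
Conditions: 37% aq. CH2O, pyrrolidine (20 mol %), propionic acid (40 mol %), i-PrOH, 40 °C
Reagents that add atoms: formaldehyde, C=O
Why: Amine-catalysed α-methylenation: Mannich condensation with formaldehyde through the enamine of the open hydroxy-aldehyde tautomer, then elimination of the amine. The excess of carboxylic acid keeps the amine protonated, which should suppress aza-Michael addition to the C8 acrylate and base-induced side-chain lactonisation, and the product recloses to the lactol.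

Step 18
Reactants: 26 11(13)-methylene lactol
Product: 27 target acid (5S,6S,7S,8S,10S; 3'R)
Conditions: NaClO2, NaH2PO4, 2-methylbut-2-ene, t-BuOH–H2O, 0 °C; pH 4–5; reversed-phase isolation
Reagents that add atoms: sodium chlorite, [Na+].[O-]Cl=O
Why: Pinnick oxidation acts on the open hydroxy-enal tautomer and leaves the alcohols, the electron-poor acrylate and, with the scavenger, the terminal alkenes alone. The carboxyl is formed last and in buffer because the cis C6 hydroxyl would close a lactone under stronger acid.

## Compound list

1 | ethyl sorbate, ethyl (2E,4E)-hexa-2,4-dienoate | C/C=C/C=C/C(=O)OCC | starting material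
2 | ethyl (3E)-hexa-3,5-dienoate | C=C/C=C/CC(=O)OCC | intermediate
3 | methacrolein (2-methylprop-2-enal) | C=C(C)C=O | starting material
4 | ethyl 2-[(1S,6R)-6-formyl-6-methylcyclohex-2-en-1-yl]acetate | O=C[C@]1(C)CCC=C[C@@H]1CC(=O)OCC | intermediate
5 | ethyl 2-[(1S,6S)-6-ethenyl-6-methylcyclohex-2-en-1-yl]acetate | C=C[C@]1(C)CCC=C[C@@H]1CC(=O)OCC | intermediate
6 | ethyl 3-(dimethylamino)-2-[(1R,6S)-6-ethenyl-6-methylcyclohex-2-en-1-yl]propanoate (C-2 epimers) | C=C[C@]1(C)CCC=C[C@@H]1C(CN(C)C)C(=O)OCC | intermediate
7 | trimethylammonium iodide of 6 | C=C[C@]1(C)CCC=C[C@@H]1C(C[N+](C)(C)C)C(=O)OCC.[I-] | intermediate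
8 | ethyl 2-[(1S,6S)-6-ethenyl-6-methylcyclohex-2-en-1-yl]prop-2-enoate | C=C[C@]1(C)CCC=C[C@@H]1C(=C)C(=O)OCC | intermediate
9 | 6β,7β-epoxide of 8 | C=C[C@]1(C)CC[C@H]2O[C@H]2[C@@H]1C(=C)C(=O)OCC | intermediate
10 | C15 allylic alcohol with 6β,7β-epoxide | C=C[C@]1(C)CC[C@H]2O[C@H]2[C@@H]1C(=C)CO | intermediate
11 | 15-O-tert-butyldimethylsilyl ether of 10 | C=C[C@]1(C)CC[C@H]2O[C@H]2[C@@H]1C(=C)CO[Si](C)(C)C(C)(C)C | intermediate
12 | 6β-hydroxy-7α-(phenylselanyl) compound | C=C[C@]1(C)CC[C@H]([Se]c2ccccc2)[C@@H](O)[C@@H]1C(=C)CO[Si](C)(C)C(C)(C)C | intermediate
13 | (1R,5S,6S)-6-[3-(tert-butyldimethylsilyloxy)prop-1-en-2-yl]-5-ethenyl-5-methylcyclohex-2-en-1-ol | C=C[C@]1(C)CC=C[C@@H](O)[C@@H]1C(=C)CO[Si](C)(C)C(C)(C)C | intermediate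
14 | ethyl vinyl ether | C=COCC | starting material
15 | 6β-O-(2-bromo-1-ethoxyethyl) ether of 13 (acetal epimers) | C=C[C@]1(C)CC=C[C@@H](OC(OCC)CBr)[C@@H]1C(=C)CO[Si](C)(C)C(C)(C)C | intermediate
16 | 2,2,6,6-tetramethylpiperidin-1-oxyl | CC1(C)CCCC(C)(C)N1[O] | starting material
17 | cis-fused 2-ethoxyhexahydrobenzofuran with 8α-aminoxy group (acetal epimers) | C=C[C@]1(C)C[C@H](ON3C(C)(C)CCCC3(C)C)[C@H]2CC(OCC)O[C@H]2[C@@H]1C(=C)CO[Si](C)(C)C(C)(C)C | intermediate
18 | 8α-alcohol | C=C[C@]1(C)C[C@H](O)[C@H]2CC(OCC)O[C@H]2[C@@H]1C(=C)CO[Si](C)(C)C(C)(C)C | intermediate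
19 | (R)-2-(2,2-dimethyl-1,3-dioxolan-4-yl)ethanol | OCC[C@@H]1COC(C)(C)O1 | starting material
20 | (R)-2-(2,2-dimethyl-1,3-dioxolan-4-yl)acetaldehyde | O=CC[C@@H]1COC(C)(C)O1 | intermediate
21 | 2-[(4R)-2,2-dimethyl-1,3-dioxolan-4-yl]prop-2-enal | C=C(C=O)[C@@H]1COC(C)(C)O1 | intermediate
22 | 2-[(4R)-2,2-dimethyl-1,3-dioxolan-4-yl]prop-2-enoic acid | C=C(C(=O)O)[C@@H]1COC(C)(C)O1 | intermediate
23 | mixed anhydride of 22 with 2,4,6-trichlorobenzoic acid | C=C(C(=O)OC(=O)c1c(Cl)cc(Cl)cc1Cl)[C@@H]1COC(C)(C)O1 | intermediate
24 | 8α ester (ethyl acetal; acetonide; 15-O-silyl) | C=C[C@]1(C)C[C@H](OC(=O)C(=C)[C@@H]3COC(C)(C)O3)[C@H]2CC(OCC)O[C@H]2[C@@H]1C(=C)CO[Si](C)(C)C(C)(C)C | intermediate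
25 | lactol with free 15-OH and side-chain diol | C=C[C@]1(C)C[C@H](OC(=O)C(=C)[C@@H](O)CO)[C@H]2CC(O)O[C@H]2[C@@H]1C(=C)CO | intermediate
26 | 11(13)-methylene lactol | C=C[C@]1(C)C[C@H](OC(=O)C(=C)[C@@H](O)CO)[C@H]2C(=C)C(O)O[C@H]2[C@@H]1C(=C)CO | intermediate
27 | CNP0348657.4 | C=C[C@]1(C)C[C@H](OC(=O)C(=C)[C@@H](O)CO)[C@@H](C(=C)C(=O)O)[C@@H](O)[C@@H]1C(=C)CO | target

## Step count and least certain steps

Total: 18 steps. Longest linear sequence: 15 steps (steps 1–11 and 15–18); the side-chain acid takes 3 steps (12–14).

Step 10 (key step). Most likely to go wrong: the nitroxide couples with the primary C11 radical before ring closure if its concentration rises, stannyl radicals are wasted on the nitroxide, or the C8 radical is captured on the concave face. Fallback, from 15 back to 18: oxygen replaces the nitroxide in a tin hydride chain. Bu3SnH is added slowly to 15 in toluene under a slow stream of dry air at room temperature; the cyclised C8 radical takes up oxygen and the peroxyl radical carries the chain, giving the 8α-hydroperoxide F1. PPh3 reduces it to 18, and step 11 is then not needed.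

Step 2. Most likely to go wrong: insufficient endo preference with a 2-methyl dienophile, insufficient enantioselectivity with this 1-alkyl diene, or the opposite facial sense. Fallback, from 3 back to 5: chirality transfer replaces endo control.
- 3 and 2-(triisopropylsilyloxy)buta-1,3-diene F2 react under the same kind of oxazaborolidinium catalysis, in a cycloaddition that creates only the quaternary centre, to give (R)-1-methyl-4-(triisopropylsilyloxy)cyclohex-3-ene-1-carbaldehyde F3.
- Wittig methylenation gives the silyl enol ether F4.
- Saegusa–Ito oxidation (Pd(OAc)2, O2, DMSO) gives (S)-4-ethenyl-4-methylcyclohex-2-en-1-one F5.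
- Reagent-controlled CBS reduction ((R)-oxazaborolidine, catecholborane) gives (1S,4S)-4-ethenyl-4-methylcyclohex-2-en-1-ol F6.
- Johnson–Claisen rearrangement with triethyl orthoacetate F7 (propionic acid cat., 140 °C) delivers the acetate arm to C5 on the face of the hydroxyl and returns 5.

Step 5. Most likely to go wrong: poor facial selectivity of the epoxidation, because the ring can adopt two half-chair forms of similar energy. Fallback, from 5 back to 13: stereospecific iodolactonisation followed by inversion, which does not depend on facial bias.
- LiOH hydrolysis gives the acid F8.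
- I2/NaHCO3 gives the cis-fused iodolactone F9 (lactone oxygen at C6, iodine at C7 on the other face).
- DBU gives the unsaturated lactone F10 with the C7=C8 alkene.
- Methylenation as in step 4 gives the α-methylene lactone F11.
- i-Bu2AlH gives the diol F12, and TBSCl at the primary hydroxyl gives the silyl ether F13, the C6 epimer of 13.
- Mitsunobu inversion (4-nitrobenzoic acid, PPh3, DIAD) gives the 4-nitrobenzoate F14, and K2CO3/MeOH returns 13.

Step 17. Most likely to go wrong: catalyst loss by aza-Michael addition to the C8 acrylate, slow reaction of a substrate that is mostly lactol, or side-chain lactonisation with loss of the C8 ester. Fallback, from 24 back to 26: the order of unmasking is changed. TESOTf/2,4,6-collidine then water cleaves the aldehyde-derived ethyl acetal selectively and gives the lactol F15 with acetonide and silyl ether retained. CH2=NMe2+ I−/Et3N in CH2Cl2 gives the methylene lactol F16, and AcOH–H2O–THF then gives 26.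

Step 18. Most likely to go wrong: closure of the C6 hydroxyl onto the new carboxyl during oxidation, acidification or chromatography, or slow oxidation because little open aldehyde is present. Fallback, from 26 back to 27: the crude carboxylate from the chlorite oxidation is not acidified but alkylated at once (allyl bromide, NaHCO3, DMF) to the allyl ester F17, which is purified on silica. Pd(PPh3)4 (zerovalent palladium) with PhSiH3 in THF then releases 27 under neutral conditions.

## Further compounds

F1 | step 10 | 8α-hydroperoxide of the cyclised acetal | C=C[C@]1(C)C[C@H](OO)[C@H]2CC(OCC)O[C@H]2[C@@H]1C(=C)CO[Si](C)(C)C(C)(C)C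
F2 | step 2 | 2-(triisopropylsilyloxy)buta-1,3-diene | C=CC(=C)O[Si](C(C)C)(C(C)C)C(C)C
F3 | step 2 | (R)-1-methyl-4-(triisopropylsilyloxy)cyclohex-3-ene-1-carbaldehyde | O=C[C@]1(C)CCC(O[Si](C(C)C)(C(C)C)C(C)C)=CC1
F4 | step 2 | (R)-[(4-ethenyl-4-methylcyclohex-1-en-1-yl)oxy]triisopropylsilane | C=C[C@]1(C)CCC(O[Si](C(C)C)(C(C)C)C(C)C)=CC1
F5 | step 2 | (S)-4-ethenyl-4-methylcyclohex-2-en-1-one | C=C[C@]1(C)CCC(=O)C=C1
F6 | step 2 | (1S,4S)-4-ethenyl-4-methylcyclohex-2-en-1-ol | C=C[C@]1(C)CC[C@H](O)C=C1
F7 | step 2 | triethyl orthoacetate | CC(OCC)(OCC)OCC
F8 | step 5 | 2-[(1S,6S)-6-ethenyl-6-methylcyclohex-2-en-1-yl]acetic acid | C=C[C@]1(C)CCC=C[C@@H]1CC(=O)O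
F9 | step 5 | cis-fused iodolactone (O6 α, 7β-iodide) | C=C[C@]1(C)CC[C@@H](I)[C@@H]2OC(=O)C[C@H]12
F10 | step 5 | cis-fused unsaturated lactone (C7=C8) | C=C[C@]1(C)CC=C[C@@H]2OC(=O)C[C@H]12
F11 | step 5 | cis-fused α-methylene lactone | C=C[C@]1(C)CC=C[C@@H]2OC(=O)C(=C)[C@H]12
F12 | step 5 | 6α,15-diol | C=C[C@]1(C)CC=C[C@H](O)[C@@H]1C(=C)CO
F13 | step 5 | 15-O-tert-butyldimethylsilyl 6α-alcohol (C6 epimer of 13) | C=C[C@]1(C)CC=C[C@H](O)[C@@H]1C(=C)CO[Si](C)(C)C(C)(C)C
F14 | step 5 | 6β-(4-nitrobenzoate) | C=C[C@]1(C)CC=C[C@@H](OC(=O)c2ccc(cc2)[N+](=O)[O-])[C@@H]1C(=C)CO[Si](C)(C)C(C)(C)C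
F15 | step 17 | lactol with acetonide and silyl ether retained | C=C[C@]1(C)C[C@H](OC(=O)C(=C)[C@@H]3COC(C)(C)O3)[C@H]2CC(O)O[C@H]2[C@@H]1C(=C)CO[Si](C)(C)C(C)(C)C
F16 | step 17 | 11(13)-methylene lactol with acetonide and silyl ether retained | C=C[C@]1(C)C[C@H](OC(=O)C(=C)[C@@H]3COC(C)(C)O3)[C@H]2C(=C)C(O)O[C@H]2[C@@H]1C(=C)CO[Si](C)(C)C(C)(C)C
F17 | step 18 | allyl ester of 27 | C=C[C@]1(C)C[C@H](OC(=O)C(=C)[C@@H](O)CO)[C@@H](C(=C)C(=O)OCC=C)[C@@H](O)[C@@H]1C(=C)CO
A1 | alternative 1 | (R)-5-(tert-butyldimethylsilyloxy)-3-methylcyclohex-2-en-1-one | CC1=CC(=O)C[C@H](O[Si](C)(C)C(C)(C)C)C1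
A2 | alternative 1 | allene (propa-1,2-diene) | C=C=C
A3 | alternative 1 | cis-fused methylenecyclobutane photoadduct | C2[C@]1(C)C[C@@H](O[Si](C)(C)C(C)(C)C)CC(=O)[C@@H]1C2=C
A4 | alternative 1 | ethylene | C=C
A5 | alternative 2 | acyclic methyl enol ether–(E)-allylsilane | C=C(OC)[C@@H](C(C)=C)[C@@H](O[Si](C)(C)C(C)(C)C)[C@H](C(=C)CO[Si](C)(C)C(C)(C)C)/C(C)=C/C[Si](C)(C)C
A6 | alternative 2 | cyclohexane with C8 dimethyl ketal and C10 methyl/vinyl carbon | C=C[C@]1(C)CC(OC)(OC)[C@@H](C(C)=C)[C@@H](O[Si](C)(C)C(C)(C)C)[C@@H]1C(=C)CO[Si](C)(C)C(C)(C)C
A7 | alternative 3 | methyl (R)-3-(tert-butyldimethylsilyloxy)cyclohex-1-ene-1-carboxylate | COC(=O)C1=C[C@H](O[Si](C)(C)C(C)(C)C)CCC1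
A8 | alternative 3 | 2-bromoallyl 4-methoxybenzyl ether | C=C(Br)COCc1ccc(OC)cc1
A9 | alternative 3 | methyl 1-methyl-2-alkenyl-3-silyloxycyclohexanecarboxylate | COC(=O)[C@]1(C)CCC[C@@H](O[Si](C)(C)C(C)(C)C)[C@@H]1C(=C)COCc1ccc(OC)cc1
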